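**Assumption:** the target is the (2S,2''R) diastereomer encoded by the SMILES (2'' is the side-chain stereocenter); compounds 1, 6 and 11 are bought.

## Retrosynthetic overview

1. Ring C is closed last: O1–C2 by oxa-Michael closure of a 2'-hydroxychalcone, made by Claisen–Schmidt condensation of acetophenone 10 (ring A) with aldehyde 12 (ring B). Rings A and B are bought.
2. Key disconnection: the aryl–CH2 bond of the lavandulyl group, formed from aryl bromide 8 and acid 5 in a light-driven nickel decarboxylative coupling (CO2 is the traceless handle).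
3. Acid 5 comes from aldehyde 4, which comes from Norrish type 1 ring opening of 2,2-dimethyl ketone 3, made by reductive methylation of (R)-carvone. The carvone stereocenter becomes C2'' (R).
4. C2 (S) arises in the ring closure without useful bias. The carvone-derived center makes the C2 epimers diastereomers, so they are separated on achiral silica and the (2R) epimer is re-equilibrated and recycled.

## Route

**Step 1**
Reactants: 1 (R)-(−)-carvone
Product: 3 (5R)-2,2-dimethyl-5-(prop-1-en-2-yl)cyclohexan-1-one, via lithium enolate 2 (not isolated)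
Conditions: LiBH(s-Bu)3 (1.05 equiv), THF, −78 °C; then MeI (3 equiv), −78 °C to rt; aq NH4Cl work-up
Reagents that add atoms: iodomethane, CI
Why: Conjugate hydride delivery to the β-unsubstituted enone (1,4-reduction) gives the regiodefined enolate 2, which is C-methylated at the methyl-bearing carbon (reductive alkylation); the carvone stereocenter is untouched and C2 becomes a non-stereogenic gem-dimethyl carbon.

**Step 2**
Reactants: 3 (5R)-2,2-dimethyl-5-(prop-1-en-2-yl)cyclohexan-1-one
Product: 4 (3R)-6-methyl-3-(prop-1-en-2-yl)hept-5-enal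
Conditions: hν (300 nm, Pyrex flow coil), degassed pentane (0.02 M), 20 °C, stopped at about 70% conversion, recovered 3 recycled
Reagents that add atoms: none
Why: Norrish type 1 α-cleavage on the quaternary side gives an acyl/tertiary-alkyl biradical whose acyl radical takes a C3 hydrogen through a six-membered transition state, opening the ring to the aldehyde and placing the trisubstituted (prenyl) double bond regiospecifically; the stereocenter lies outside the reacting atoms and becomes the (R) lavandulyl carbon.

**Step 3**
Reactants: 4 (3R)-6-methyl-3-(prop-1-en-2-yl)hept-5-enal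
Product: 5 (3R)-6-methyl-3-(prop-1-en-2-yl)hept-5-enoic acid
Conditions: NaClO2 (2 equiv), NaH2PO4 (3 equiv), 2-methylbut-2-ene (20 equiv), t-BuOH/H2O, 0 °C to rt
Reagents that add atoms: sodium chlorite, [Na+].[O-]Cl=O
Why: Pinnick oxidation is selective for the aldehyde, the excess 2-methylbut-2-ene removes HOCl before it reaches the two alkenes, and the β-stereocenter cannot epimerise.

**Step 4**
Reactants: 6 1-(2,6-dihydroxy-4-methoxyphenyl)ethan-1-one
Product: 7 1-[2-hydroxy-4-methoxy-6-(methoxymethoxy)phenyl]ethan-1-one
Conditions: MOMCl (1.1 equiv), i-Pr2NEt (1.5 equiv), CH2Cl2, 0 °C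
Reagents that add atoms: chloromethyl methyl ether, COCCl
Why: The two hydroxyls of 6 are equivalent, and after one MOM etherification the remaining phenol is locked in a hydrogen bond to the acetyl group, so the reaction stops at the mono ether.

**Step 5**
Reactants: 7 1-[2-hydroxy-4-methoxy-6-(methoxymethoxy)phenyl]ethan-1-one
Product: 8 1-[3-bromo-2-hydroxy-4-methoxy-6-(methoxymethoxy)phenyl]ethan-1-one
Conditions: NBS (1.0 equiv), MeCN, −20 to 0 °C
Reagents that add atoms: N-bromosuccinimide, O=C1CCC(=O)N1Br
Why: Electrophilic aromatic bromination goes ortho to the free chelated phenol (C3, between OH and OMe) rather than to the more crowded C5 between OMe and OMOM, as expected by analogy with the 4,6-dimethoxy compound.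

**Step 6**
Reactants: 5 (3R)-6-methyl-3-(prop-1-en-2-yl)hept-5-enoic acid and 8 1-[3-bromo-2-hydroxy-4-methoxy-6-(methoxymethoxy)phenyl]ethan-1-one
Product: 10 1-{2-hydroxy-4-methoxy-6-(methoxymethoxy)-3-[(2R)-5-methyl-2-(prop-1-en-2-yl)hex-4-en-1-yl]phenyl}ethan-1-one, via phthalimide ester 9 (not isolated)
Conditions: 5 (1.5 equiv), N-hydroxyphthalimide, DIC, DMAP (cat.), CH2Cl2, rt, filter and evaporate; then 8 (1.0 equiv), NiBr2·DME (10 mol%), dtbbpy (12 mol%), Hantzsch ester (2 equiv), DMA, 390–405 nm LEDs, 25 °C, argon, no base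
Reagents that add atoms: none
Why: Proposed new method: a light-driven nickel decarboxylative aryl–alkyl coupling has not been shown at a 2,6-dioxygenated aryl bromide that carries a free chelated ortho-phenol. Mechanistic reasoning: the photoexcited Hantzsch ester/phthalimide ester donor–acceptor pair transfers one electron and loss of CO2 gives the primary lavandulyl radical; bromide 8 adds oxidatively to zerovalent (dtbbpy)nickel; the divalent arylnickel bromide traps the small primary radical and the trivalent nickel species eliminates the aryl–CH2 bond. It should tolerate this substrate because the two ortho oxygens are much smaller than the ortho methyls that block mesityl-nickel, the base-free medium keeps the phenol neutral so it does not chelate nickel, and excited-state proton transfer keeps the hydroxy ketone photostable. The stereocenter is β to the radical and is not touched, and the only radical clock (3-exo attack on the fully substituted isopropenyl carbon, leading to a 1,2-alkenyl shift) is expected to be slower than capture by nickel. Closest known reaction type: Hantzsch-ester photochemical nickel-catalysed reductive coupling of N-acyloxyphthalimides with unhindered aryl bromides.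

**Step 7**
Reactants: 11 2,5-dihydroxybenzaldehyde
Product: 12 2,5-bis(methoxymethoxy)benzaldehyde
Conditions: MOMCl (3 equiv), i-Pr2NEt (4 equiv), DMAP (cat.), CH2Cl2, 0 °C to reflux
Reagents that add atoms: chloromethyl methyl ether, COCCl
Why: Standard MOM etherification of both phenols, so the aldehyde condenses cleanly in strong base and the hydroquinone is not oxidised.

**Step 8**
Reactants: 10 1-{2-hydroxy-4-methoxy-6-(methoxymethoxy)-3-[(2R)-5-methyl-2-(prop-1-en-2-yl)hex-4-en-1-yl]phenyl}ethan-1-one and 12 2,5-bis(methoxymethoxy)benzaldehyde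
Product: 15 (2S)-2-[2,5-bis(methoxymethoxy)phenyl]-7-methoxy-5-(methoxymethoxy)-8-[(2R)-5-methyl-2-(prop-1-en-2-yl)hex-4-en-1-yl]-2,3-dihydro-4H-chromen-4-one, via chalcone 13 (not isolated), via epimeric flavanone mixture 14 (not isolated)
Conditions: KOH (50% aq, 10 equiv), EtOH, rt, 48 h; AcOH to pH 7, reflux, 24 h; preparative HPLC (silica, hexane/EtOAc); (2R) fraction returned to KOAc/EtOH reflux and re-separated
Reagents that add atoms: none
Why: Claisen–Schmidt condensation gives the E-chalcone 13, and buffered reflux closes ring C by 6-endo oxa-Michael addition of the only free phenol (the one next to the lavandulyl group), which fixes the 8-lavandulyl regiochemistry; C2 forms about 1:1 because the carvone-derived center is too remote to bias it, but that center makes the epimers diastereomers, so they are separated without any chiral agent and the (2R) epimer is re-equilibrated through the chalcone and recycled, converging on (2S).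

**Step 9**
Reactants: 15 (2S)-2-[2,5-bis(methoxymethoxy)phenyl]-7-methoxy-5-(methoxymethoxy)-8-[(2R)-5-methyl-2-(prop-1-en-2-yl)hex-4-en-1-yl]-2,3-dihydro-4H-chromen-4-one
Product: 16 (2S)-2-(2,5-dihydroxyphenyl)-5-hydroxy-7-methoxy-8-[(2R)-5-methyl-2-(prop-1-en-2-yl)hex-4-en-1-yl]-2,3-dihydro-4H-chromen-4-one
Conditions: HCl (1 M) in MeOH, 35–40 °C, monitored, then NaHCO3 work-up
Reagents that add atoms: none
Why: Acid-catalysed acetal exchange removes the three MOM groups; the side chain is flanked only by the ring oxygen and the 7-OMe, so no phenol can add to its alkenes, and flavanone C2 does not epimerise under mild acid.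

## Compound list

1 | (R)-(−)-carvone, (5R)-2-methyl-5-(prop-1-en-2-yl)cyclohex-2-en-1-one | C=C(C)[C@@H]1CC=C(C)C(=O)C1 | starting material
2 | lithium (5R)-2-methyl-5-(prop-1-en-2-yl)cyclohex-1-en-1-olate | [Li+].C=C(C)[C@@H]1CCC(C)=C([O-])C1 | intermediate (not isolated)
3 | (5R)-2,2-dimethyl-5-(prop-1-en-2-yl)cyclohexan-1-one | C=C(C)[C@@H]1CCC(C)(C)C(=O)C1 | intermediate
4 | (3R)-6-methyl-3-(prop-1-en-2-yl)hept-5-enal | C=C(C)[C@H](CC=C(C)C)CC=O | intermediate
5 | (3R)-6-methyl-3-(prop-1-en-2-yl)hept-5-enoic acid | C=C(C)[C@H](CC=C(C)C)CC(=O)O | intermediate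
6 | 1-(2,6-dihydroxy-4-methoxyphenyl)ethan-1-one | CC(=O)c1c(O)cc(OC)cc1O | starting material
7 | 1-[2-hydroxy-4-methoxy-6-(methoxymethoxy)phenyl]ethan-1-one | COCOc1cc(OC)cc(O)c1C(C)=O | intermediate
8 | 1-[3-bromo-2-hydroxy-4-methoxy-6-(methoxymethoxy)phenyl]ethan-1-one | COCOc1cc(OC)c(Br)c(O)c1C(C)=O | intermediate
9 | 1,3-dioxoisoindolin-2-yl (3R)-6-methyl-3-(prop-1-en-2-yl)hept-5-enoate | C=C(C)[C@H](CC=C(C)C)CC(=O)ON1C(=O)c2ccccc2C1=O | intermediate (not isolated)
10 | 1-{2-hydroxy-4-methoxy-6-(methoxymethoxy)-3-[(2R)-5-methyl-2-(prop-1-en-2-yl)hex-4-en-1-yl]phenyl}ethan-1-one | C=C(C)[C@H](CC=C(C)C)Cc1c(OC)cc(OCOC)c(C(C)=O)c1O | intermediate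
11 | 2,5-dihydroxybenzaldehyde | O=Cc1cc(O)ccc1O | starting material
12 | 2,5-bis(methoxymethoxy)benzaldehyde | COCOc1ccc(OCOC)c(C=O)c1 | intermediate
13 | (2E)-3-[2,5-bis(methoxymethoxy)phenyl]-1-{2-hydroxy-4-methoxy-6-(methoxymethoxy)-3-[(2R)-5-methyl-2-(prop-1-en-2-yl)hex-4-en-1-yl]phenyl}prop-2-en-1-one | C=C(C)[C@H](CC=C(C)C)Cc1c(OC)cc(OCOC)c(C(=O)/C=C/c2cc(OCOC)ccc2OCOC)c1O | intermediate (not isolated)
14 | (2RS)-2-[2,5-bis(methoxymethoxy)phenyl]-7-methoxy-5-(methoxymethoxy)-8-[(2R)-5-methyl-2-(prop-1-en-2-yl)hex-4-en-1-yl]-2,3-dihydro-4H-chromen-4-one, both C2 epimers | C=C(C)[C@H](CC=C(C)C)Cc1c(OC)cc(OCOC)c2c1OC(c1cc(OCOC)ccc1OCOC)CC2=O | intermediate (not isolated)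
15 | (2S)-2-[2,5-bis(methoxymethoxy)phenyl]-7-methoxy-5-(methoxymethoxy)-8-[(2R)-5-methyl-2-(prop-1-en-2-yl)hex-4-en-1-yl]-2,3-dihydro-4H-chromen-4-one | C=C(C)[C@H](CC=C(C)C)Cc1c(OC)cc(OCOC)c2c1O[C@H](c1cc(OCOC)ccc1OCOC)CC2=O | intermediate
16 | (2S)-2-(2,5-dihydroxyphenyl)-5-hydroxy-7-methoxy-8-[(2R)-5-methyl-2-(prop-1-en-2-yl)hex-4-en-1-yl]-2,3-dihydro-4H-chromen-4-one | C=C(C)[C@H](CC=C(C)C)Cc1c(OC)cc(O)c2c1O[C@H](c1cc(O)ccc1O)CC2=O | target

## Step count and risks

Total steps: 9. Longest linear sequence: 6 (steps 1, 2, 3, 6, 8, 9).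

**Step 6 (the proposed new coupling).** Risks: slow radical capture at the di-ortho-substituted arylnickel, hydrogen transfer from the Hantzsch ester to the radical, hydrodebromination of 8, and binding of divalent nickel by the keto-phenol. Fallback with known chemistry, setting out from acid 5 through its ester 9: 9 is irradiated with blue LEDs and bis(catecholato)diboron in DMAc, and the crude catechol boronate is exchanged with pinacol/Et3N to give 2-[(2S)-5-methyl-2-(prop-1-en-2-yl)hex-4-en-1-yl]-4,4,5,5-tetramethyl-1,3,2-dioxaborolane F1. The descriptor is S only because boron ranks below carbon; the spatial arrangement is unchanged. F1 and bromide 8 are then joined by a thermal B-alkyl Suzuki–Miyaura coupling (Pd(OAc)2, RuPhos, K3PO4, toluene/H2O, 90 °C), a catalyst class suited to di-ortho-substituted aryl halides, which returns to the route at 10.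

**Step 2 (Norrish type 1 ring opening).** Risks: the competing ketene channel, and secondary photolysis of aldehyde 4 (Norrish type 2 abstraction of the allylic γ-hydrogen, or oxetane formation with its own alkenes), which is why conversion is held near 70%. Fallback, setting out from ketone 3: NH2OH·HCl and NaOAc in EtOH give (1E,5R)-2,2-dimethyl-5-(prop-1-en-2-yl)cyclohexan-1-one oxime F2, with the OH anti to the quaternary carbon. p-TsCl in pyridine (0 to 60 °C) forms the O-(4-methylbenzenesulfonyl) oxime F3, which is not isolated and undergoes Beckmann fragmentation: the anti quaternary carbon leaves as a tertiary cation and loses a C3 proton, giving (3R)-6-methyl-3-(prop-1-en-2-yl)hept-5-enenitrile F4. The minor terminal-alkene isomer is removed on AgNO3-impregnated silica. i-Bu2AlH (toluene, −78 °C, then aqueous acid) returns to the route at aldehyde 4.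

**Step 8 (C2 configuration).** Risk: the two C2 epimers, which differ only relative to a remote center, may not separate on achiral silica. Fallback, setting out from the unresolved mixture 14: it is deprotected under the step 9 conditions to a mixture of 16 and its epimer (2R)-2-(2,5-dihydroxyphenyl)-5-hydroxy-7-methoxy-8-[(2R)-5-methyl-2-(prop-1-en-2-yl)hex-4-en-1-yl]-2,3-dihydro-4H-chromen-4-one F5. This mixture is stirred as a slurry in degassed aqueous EtOH with Et3N (0.2 equiv) and seeds of 16 taken from an analytical reversed-phase HPLC cut. F5 ring-opens to the chalcone and re-closes while the seeded diastereomer crystallises (crystallization-induced diastereomer transformation), returning to the route at 16. Which epimer crystallises cannot be predicted, and the open chalcone can also re-close through the 5-OH; that 6-lavandulyl isomer stays in the liquor and keeps equilibrating.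

## Further compounds

F1 | step 6 | 2-[(2S)-5-methyl-2-(prop-1-en-2-yl)hex-4-en-1-yl]-4,4,5,5-tetramethyl-1,3,2-dioxaborolane | C=C(C)[C@H](CC=C(C)C)CB1OC(C)(C)C(C)(C)O1
F2 | step 2 | (1E,5R)-2,2-dimethyl-5-(prop-1-en-2-yl)cyclohexan-1-one oxime | C=C(C)[C@@H]1CCC(C)(C)/C(=N/O)C1
F3 | step 2 | (1E,5R)-2,2-dimethyl-5-(prop-1-en-2-yl)cyclohexan-1-one O-(4-methylbenzenesulfonyl)oxime | C=C(C)[C@@H]1CCC(C)(C)/C(=N/OS(=O)(=O)c2ccc(C)cc2)C1
F4 | step 2 | (3R)-6-methyl-3-(prop-1-en-2-yl)hept-5-enenitrile | C=C(C)[C@H](CC=C(C)C)CC#N
F5 | step 8 | (2R)-2-(2,5-dihydroxyphenyl)-5-hydroxy-7-methoxy-8-[(2R)-5-methyl-2-(prop-1-en-2-yl)hex-4-en-1-yl]-2,3-dihydro-4H-chromen-4-one | C=C(C)[C@H](CC=C(C)C)Cc1c(OC)cc(O)c2c1O[C@@H](c1cc(O)ccc1O)CC2=O
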